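**Plan**

- Retrosynthesis: the pyranone ring is cut at O1–C2 and C3=C4 (lactone-forming condensation of a salicylaldehyde with 2,4-dihydroxyphenylacetic acid), then the formyl carbon at C4–C4a. Ring A is then cut at C5–C6, C6–C7, C8–C8a and C4a–C8a into a 2-methoxyvinyl diazo ketone and a siloxyalkyne.
- Enabling feature: ring A carries five substituents, with oxygen at C5 (methyl ether), C7 (free OH) and C8a (lactone O), and the quaternary 1,1-dimethylallyl carbon on C8 between O7 and O8a. An alkyne bearing that quaternary carbon and a silyloxy group maps onto C8–C7, and a methoxy-substituted vinylketene onto C8a, C6, C5 and C4a, so each oxygen arrives in a different state.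
- Forward order: ring A first (benzannulation), then C4 by ortho-formylation next to the phenol the annulation releases, then the pyranone ring with the dihydroxyphenyl ring brought in whole, then one deprotection.
- Stereochemistry: the target has no stereocentre and no stereogenic double bond. Only regiochemistry must be controlled, in the ketene–alkyne cycloaddition and in the formylation.

Key step: step 4

Remark on the chemistry: the phenol released by the annulation is used as the future lactone oxygen O1 and the silyl ether as masked O7, because magnesium-mediated formylation goes ortho to a free phenol. The parent 2-alkyl-5-methoxyresorcinol is symmetric, so either assignment gives the same compound.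

**Route**

Step 1
Reactants: 1 3,3-dimethoxybutan-2-one
Product: 2 3-methoxybut-3-en-2-one
Conditions: TsOH·H2O (cat.), hydroquinone (trace), neat, 140–150 °C, MeOH distilled off
Reagents that add atoms: none
Why: Acid-catalysed elimination of methanol from the ketal through an oxocarbenium ion should give the 2-alkoxy enone, and distilling off methanol drives the equilibrium.

Step 2
Reactants: 2 3-methoxybut-3-en-2-one
Product: 4 1-diazo-3-methoxybut-3-en-2-one, via trifluoroacetyl ketone 3 (not isolated)
Conditions: LiN(SiMe3)2, THF, −78 °C; CF3CO2CH2CF3; aq. NH4Cl; then MsN3, Et3N, H2O (1 equiv), MeCN, rt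
Reagents that add atoms: methanesulfonyl azide, CS(=O)(=O)N=[N+]=[N-]
Why: Detrifluoroacetylative (Regitz-type deacylative) diazo transfer: the methyl group is the only enolisable position, its kinetic enolate is trifluoroacetylated, and the activated diketone transfers the diazo group with loss of the trifluoroacetyl unit, a sequence developed for enones that do not tolerate direct diazo transfer.

Step 3
Reactants: 5 methyl 2,2-dimethylbut-3-enoate
Product: 8 triisopropyl[(3,3-dimethylpent-4-en-1-yn-1-yl)oxy]silane, via dibromo enolate 6 (not isolated), via lithium ynolate 7 (not isolated)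
Conditions: CH2Br2, lithium 2,2,6,6-tetramethylpiperidide (LiTMP), THF, −78 °C; then LiN(SiMe3)2; then n-BuLi, −78 → 0 °C; then i-Pr3SiCl, −78 °C → rt
Reagents that add atoms: dibromomethane, BrCBr; chlorotriisopropylsilane, CC(C)[Si](Cl)(C(C)C)C(C)C
Why: Kowalski ester homologation stopped at the ynolate: LiCHBr2 adds to the non-enolisable ester, the dibromo ketone enolate undergoes bromine–lithium exchange, the tert-alkyl group shifts in the carbenoid to give the ynolate, and the bulky silyl chloride silylates it on oxygen.

Step 4
Reactants: 4 1-diazo-3-methoxybut-3-en-2-one; 8 triisopropyl[(3,3-dimethylpent-4-en-1-yn-1-yl)oxy]silane (1.5 equiv)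
Product: 13 5-methoxy-2-(2-methylbut-3-en-2-yl)-3-(triisopropylsilyloxy)phenol, via vinylketene 9 (not isolated), via cyclobutenone 10 (not isolated), via dienylketene 11 (not isolated), via cyclohexadienone 12 (not isolated)
Conditions: hν (254 nm, low-pressure Hg lamp), ClCH2CH2Cl, rt; then 80 °C
Reagents that add atoms: none
Why: Light expels N2 from 4 and the 1-methoxyvinyl group migrates (photochemical Wolff rearrangement, forming C5–C6) to give vinylketene 9, whose carbonyl carbon is attacked by the oxygen-free, nucleophilic carbon of the polarised siloxyalkyne, so that a regiodefined [2+2] cycloaddition (C8–C8a and C6–C7) gives cyclobutenone 10. Warming opens 10 by four-electron electrocyclic cleavage of its C(=O)–C(sp3) bond to dienylketene 11, and ring A then closes by a thermally allowed disrotatory six-electron electrocyclization between the ketene carbon and the terminal CH2 carbon (C4a–C8a), after which dienone 12 tautomerises to the phenol. The closest known reaction type is the Danheiser benzannulation in its diazo ketone variant with trialkylsiloxyalkynes, which gives resorcinol monosilyl ethers with the alkyne substituent between the two oxygens. No stereocentre results, since the sp3 carbon of 10 is formed racemic and is erased by ring opening and aromatisation. The only selectivity needed is the orientation of the cycloaddition, and the donor oxygen on the alkyne secures it by making the carbon that bears the quaternary group the nucleophilic terminus. All six positions of ring A are thereby fixed in one operation, with the three oxygens delivered as OH (C8a), OSi (C7) and OMe (C5).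

Step 5
Reactants: 13 5-methoxy-2-(2-methylbut-3-en-2-yl)-3-(triisopropylsilyloxy)phenol
Product: 15 2-hydroxy-6-methoxy-3-(2-methylbut-3-en-2-yl)-4-(triisopropylsilyloxy)benzaldehyde, via salicyl alcohol 14 (not isolated)
Conditions: MgCl2 (anhydrous), Et3N, (CH2O)n, MeCN, reflux; 1 M HCl work-up
Reagents that add atoms: paraformaldehyde (as formaldehyde), C=O
Why: Casnati–Skattebøl ortho-formylation: the magnesium phenoxide delivers formaldehyde to the only free ortho carbon (C4a, the other ortho position being the quaternary substituent), and the resulting benzylic alkoxide is oxidised by hydride transfer to a second formaldehyde; 2-tert-alkylphenols are good substrates for this reaction.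

Step 6
Reactants: 15 2-hydroxy-6-methoxy-3-(2-methylbut-3-en-2-yl)-4-(triisopropylsilyloxy)benzaldehyde; 16 2,4-dihydroxyphenylacetic acid
Product: 18 4-[5-methoxy-8-(2-methylbut-3-en-2-yl)-2-oxo-7-(triisopropylsilyloxy)-2H-chromen-3-yl]-1,3-phenylene diacetate, via mixed anhydride 17 (not isolated)
Conditions: Ac2O, Et3N, 110 °C
Reagents that add atoms: acetic anhydride, CC(=O)OC(C)=O
Why: Perkin–Oglialoro coumarin synthesis: the anhydride acetylates both phenols of 16 and activates its carboxyl group, the amine-generated enolate of 17 adds to the aldehyde, and intramolecular acyl transfer to the neighbouring phenol oxygen with loss of acetic acid closes the lactone and sets C3=C4. Because the ring closure is intramolecular the hindered phenol is no obstacle, and any silyl ether exchanged for acetate in the hot anhydride would still converge in step 7.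

Step 7
Reactants: 18 4-[5-methoxy-8-(2-methylbut-3-en-2-yl)-2-oxo-7-(triisopropylsilyloxy)-2H-chromen-3-yl]-1,3-phenylene diacetate
Product: 20 3-(2,4-dihydroxyphenyl)-7-hydroxy-5-methoxy-8-(2-methylbut-3-en-2-yl)-2H-chromen-2-one, via silyl ether diol 19 (not isolated)
Conditions: K2CO3 (cat.), MeOH–THF, 0 °C → rt; concentrate; then Bu4NF, THF, 0 °C → rt; aq. NH4Cl
Reagents that add atoms: none
Why: Base-catalysed methanolysis of the two aryl acetates (Zemplén-type transesterification) followed by fluoride cleavage of the aryl O–Si bond should free all three hydroxyls. Acid is avoided because an ortho-(1,1-dimethylallyl)phenol can cyclise to a dihydrofuran, and the methyl ether, the terminal alkene and the lactone are not affected by either reagent.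

**Compound list**

1 | 3,3-dimethoxybutan-2-one | CC(=O)C(C)(OC)OC | starting material
2 | 3-methoxybut-3-en-2-one | C=C(OC)C(C)=O | intermediate
3 | 1,1,1-trifluoro-5-methoxyhex-5-ene-2,4-dione | C=C(OC)C(=O)CC(=O)C(F)(F)F | intermediate (not isolated)
4 | 1-diazo-3-methoxybut-3-en-2-one | C=C(OC)C(=O)C=[N+]=[N-] | intermediate
5 | methyl 2,2-dimethylbut-3-enoate | C=CC(C)(C)C(=O)OC | starting material
6 | lithium 1,1-dibromo-3,3-dimethylpenta-1,4-dien-2-olate | [Li+].[O-]C(=C(Br)Br)C(C)(C)C=C | intermediate (not isolated)
7 | lithium 3,3-dimethylpent-4-en-1-yn-1-olate | [Li+].[O-]C#CC(C)(C)C=C | intermediate (not isolated)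
8 | triisopropyl[(3,3-dimethylpent-4-en-1-yn-1-yl)oxy]silane | C=CC(C)(C)C#CO[Si](C(C)C)(C(C)C)C(C)C | intermediate
9 | 3-methoxybuta-1,3-dien-1-one | C=C(OC)C=C=O | intermediate (not isolated)
10 | 4-(1-methoxyethenyl)-2-(2-methylbut-3-en-2-yl)-3-(triisopropylsilyloxy)cyclobut-2-en-1-one (racemic at C4) | C=CC(C)(C)C1=C(O[Si](C(C)C)(C(C)C)C(C)C)C(C(=C)OC)C1=O | intermediate (not isolated)
11 | 5-methoxy-2-(2-methylbut-3-en-2-yl)-3-(triisopropylsilyloxy)hexa-1,3,5-trien-1-one (C2 and C5 cis on the 3,4-double bond) | C=CC(C)(C)C(=C=O)/C(O[Si](C(C)C)(C(C)C)C(C)C)=C\C(=C)OC | intermediate (not isolated)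
12 | 5-methoxy-2-(2-methylbut-3-en-2-yl)-3-(triisopropylsilyloxy)cyclohexa-2,4-dien-1-one | C=CC(C)(C)C1=C(O[Si](C(C)C)(C(C)C)C(C)C)C=C(OC)CC1=O | intermediate (not isolated)
13 | 5-methoxy-2-(2-methylbut-3-en-2-yl)-3-(triisopropylsilyloxy)phenol | C=CC(C)(C)c1c(O)cc(OC)cc1O[Si](C(C)C)(C(C)C)C(C)C | intermediate
14 | 2-(hydroxymethyl)-3-methoxy-6-(2-methylbut-3-en-2-yl)-5-(triisopropylsilyloxy)phenol | C=CC(C)(C)c1c(O)c(CO)c(OC)cc1O[Si](C(C)C)(C(C)C)C(C)C | intermediate (not isolated)
15 | 2-hydroxy-6-methoxy-3-(2-methylbut-3-en-2-yl)-4-(triisopropylsilyloxy)benzaldehyde | C=CC(C)(C)c1c(O)c(C=O)c(OC)cc1O[Si](C(C)C)(C(C)C)C(C)C | intermediate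
16 | 2,4-dihydroxyphenylacetic acid | OC(=O)Cc1ccc(O)cc1O | starting material
17 | acetic 2-(2,4-diacetoxyphenyl)acetic anhydride | CC(=O)OC(=O)Cc1ccc(OC(C)=O)cc1OC(C)=O | intermediate (not isolated)
18 | 4-[5-methoxy-8-(2-methylbut-3-en-2-yl)-2-oxo-7-(triisopropylsilyloxy)-2H-chromen-3-yl]-1,3-phenylene diacetate | C=CC(C)(C)c1c(O[Si](C(C)C)(C(C)C)C(C)C)cc(OC)c2cc(-c3ccc(OC(C)=O)cc3OC(C)=O)c(=O)oc12 | intermediate
19 | 3-(2,4-dihydroxyphenyl)-5-methoxy-8-(2-methylbut-3-en-2-yl)-7-(triisopropylsilyloxy)-2H-chromen-2-one | C=CC(C)(C)c1c(O[Si](C(C)C)(C(C)C)C(C)C)cc(OC)c2cc(-c3ccc(O)cc3O)c(=O)oc12 | intermediate (not isolated)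
20 | 3-(2,4-dihydroxyphenyl)-7-hydroxy-5-methoxy-8-(2-methylbut-3-en-2-yl)-2H-chromen-2-one | C=CC(C)(C)c1c(O)cc(OC)c2cc(-c3ccc(O)cc3O)c(=O)oc12 | target

**Count and risks**

Total steps: 7. Longest linear sequence: 6 (steps 1, 2, 4, 5, 6, 7); step 3 is the one-step side branch.

Step 4. The short-lived vinylketene may be captured too slowly by an alkyne carbon that sits next to a quaternary centre. Ketene dimerisation, acylation of the product phenol, or non-Wolff photochemistry of the enol-ether diazo ketone at 254 nm could then take over. The fallback sets out from 8 and comes back at 13. The same ketene 9 is generated without light by thermal four-electron ring opening of 3-methoxycyclobut-2-en-1-one F1. F1 is made from commercial cyclobutane-1,3-dione by O-methylation with trimethyl orthoformate and catalytic TsOH in methanol. Heating F1 with 8 in toluene at 80–110 °C releases the ketene slowly in the presence of excess alkyne and should run through 10, 11 and 12 to 13.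

Step 3. Addition of LiCHBr2 to the α-quaternary ester may be incomplete, or the 1,2-shift of the tert-alkyl group in the carbenoid may stall before the ynolate forms. The fallback sets out from 5 and comes back at 8 through ynolate 7. Ester 5 is reduced with i-Bu2AlH at −78 °C to 2,2-dimethylbut-3-enal F2. Corey–Fuchs olefination (CBr4, PPh3) gives 1,1-dibromo-3,3-dimethylpenta-1,4-diene F3, and two equivalents of n-BuLi convert it into lithium 3,3-dimethylpent-4-en-1-yn-1-ide F4. Oxidation of this acetylide with LiOOt-Bu (from t-BuOOH and LiN(SiMe3)2) gives 7, and O-silylation with i-Pr3SiOTf gives 8.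

Step 6. Enolate addition to the electron-rich, doubly ortho-substituted aldehyde may be sluggish. The activated 2-acetoxyphenylacetic unit could meanwhile be lost to self-condensation, and the silyl ether could be eroded in hot anhydride.

**Further compounds**

F1 | step 4 | 3-methoxycyclobut-2-en-1-one | COC1=CC(=O)C1
F2 | step 3 | 2,2-dimethylbut-3-enal | C=CC(C)(C)C=O
F3 | step 3 | 1,1-dibromo-3,3-dimethylpenta-1,4-diene | C=CC(C)(C)C=C(Br)Br
F4 | step 3 | lithium 3,3-dimethylpent-4-en-1-yn-1-ide | [Li+].[C-]#CC(C)(C)C=C
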